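We must choose where to keep this charge for 10 d, and two of us disagree on the direction: cold or warm.

common to all: starting material 0.40 M; reagent 0.440 M; second substrate 0.400 M; time 10 d
- north: temperature 0 °C
- south-east: temperature 25 °C
- west: at −25 °C until 5.0 d, from then on at 25 °C
- south: temperature −25 °C

- the best flask by share of target in all that became target or side product or over-reaction product; "all alike" if 1.5 percentage points covers them all (north / south-east / west / south / all alike)
- share of target in all that became target or side product or over-reaction product, north
- share of target in all that became target or side product or over-reaction product, south-east
- share of target in all that became target or side product or over-reaction product, west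
- share of target in all that became target or side product or over-reaction product, south

    starting material + reagent ⇌ target (K1 = 1.8 M⁻¹, k1 = 0.0034 M⁻¹ min⁻¹, Ea1 = 74.0 kJ mol⁻¹, ΔH1 = −33.0 kJ mol⁻¹)
    second substrate + reagent ⇌ second product (K2 = 3.5 M⁻¹, k2 = 0.0040 M⁻¹ min⁻¹, Ea2 = 81.0 kJ mol⁻¹, ΔH2 = 13.0 kJ mol⁻¹)
    starting material + target → side product (k3 = 0.019 M⁻¹ min⁻¹, Ea3 = 68.0 kJ mol⁻¹)
    target → over-reaction product (k4 = 0.0018 min⁻¹, Ea4 = 102 kJ mol⁻¹)
    (constants at 25 °C)

- percentages count the starting material that a species holds: one side product counts as two
- at 25 °C the constants are as listed, elsewhere as the activation energies and enthalpies make them

My colleague looks at barriers. The activation energy of the side step minus that of the step making target is −6.00 kJ mol⁻¹, so cooling favours the side step. The side constant over the making constant is 5.59 at 25 °C and 9.10 at −25 °C, higher in the cold. He therefore backs the south-east flask.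

I look at one concentration. Starting material attacks target at a rate proportional to [starting material] times [target]. While [starting material] stays close to its charge, target is lost in a pseudo-first-order way. In the south flask the side constant is 7.56 × 10⁻⁵ min⁻¹ M⁻¹, so the half-life of target by this step is 15.9 d, longer than the run.

I call the side constant times [starting material] times the run time the lives of target, and the south flask has 0.435. Leaving aside the way back and the over-reaction step, making and side loss balance at a level of [target] equal to the making constant times [reagent] over the side constant, and [starting material] cancels there. Target climbs towards that level with lives as its clock. With [reagent] also held at its charge, target and side product both scale with that level, so in this reckoning their share does not follow [reagent]. Counting each side product twice, my reckoning from lives gives 68.2 % for the south flask.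

In the south-east flask the same half-life starts at 91.2 min, far shorter than the run, so I expect a much lower share there. My reckoning stops at that direction, since it holds [starting material] at its charge. I back the south flask.

His ratio has its region where the height of [target] is the question and lives stand well above one: in my reckoning target then sits at its level, and a smaller ratio raises that level at the same [reagent]. The south flask stands at lives below one.

The forecast takes my side: south is best, with 6 % for north, 0.05 % for south-east, 0.35 % for west and 69 % for south, against my 68.2 %. It calls the cold flask “still in its kinetic early phase”.

South is best at 68.3 %, against 6.89 % in north, 0.492 % in west and 0.130 % in south-east. Moved alone up or down by the same factor, the settings tried shift the south answer at most in this order: starting material (6.4 points), then time (6.3 points), then reagent (0.2 points), then second substrate (under 0.05 points). In the north flask the side constant is 0.00154 min⁻¹ M⁻¹. Taking [starting material] as the mean of its charge and the 27.6 % left at 10.0 d, north has 5.67 lives, more than south. The same reckoning gives 9.64 %, and the north flask stood at 6.89 %.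

The numbers of this flask are invented; what happens was integrated by code.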